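## Analysis of the target

The target 19 is a (2S)-flavanone. A benzo ring A (C4a, C5, C6, C7, C8, C8a) is fused to the dihydropyranone ring C (O1, C2, C3, C4), and a 3,4-dihydroxyphenyl ring B sits on C2. Ring A carries four contiguous substituents: the acyl carbon C4 on C4a, O1 on C8a, an (E)-4-hydroxy-3-methylbut-2-enyl chain on C8 and a methoxy group on C7; C5 and C6 are unsubstituted. C2 is the only stereocentre, and the E double bond of the chain is a second, independent stereo element. C2 is benzylic, bears the ring oxygen and lies β to the C4 carbonyl, so base opens ring C by E1cB elimination to the 2′-hydroxychalcone, the more easily once the 4′-hydroxyl is ionised. The catechol is sensitive to oxidation, the primary allylic alcohol to ionising acid, and the trisubstituted alkene to electrophiles and hydrogenation, so hydrogenolysis, strong acid and base are excluded at the end. The difficulty is to build the 1,2,3,4-substituted ring A without regioisomers and to set a labile stereocentre late under near-neutral conditions. The strategy rests on C4: it is a lone carbonyl carbon bonded only to C4a and C3, so ring C can be read as an ortho-iodophenol (C4a, C8a, O1), one molecule of carbon monoxide (C4) and an aryl acetylene (C3, C2, ring B).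

## Retrosynthetic reasoning

**19 to 18.** The three O–H bonds of 19 are traced back to three O–Si bonds in 18. One kind of silyl ether on the catechol and on the allylic alcohol allows a single acid-buffered fluoride deprotection. Hydrogenolysis or Lewis acid dealkylation would not spare the alkene or the 7-methoxy group, and a basic deprotection would open ring C.

**18 to 16 (through 17).** The C2–H bond is cut, which removes the only stereocentre and leads to the flat flavone 16. The labile centre then appears only after every carbon–carbon bond is in place. The forward reaction must add hydride to C2 from one face under catalyst control, leave the C4 carbonyl and the isolated alkene alone, and hold the enolate as enol ether 17 so that it cannot expel the ring oxygen.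

**16 to 9, 13 and 12.** Ring C is taken apart at C4a–C4, C4–C3 and O1–C2. These bonds meet at or next to the isolated carbonyl carbon C4, so the cut gives three stable pieces: iodophenol 9 with the complete ring A pattern, carbon monoxide 13, and alkyne 12 with ring B. A cut at C2–C3 or at C4–C4a alone would need an acyl-bearing ring A and strongly basic or acidic condensations that the silyl ethers would not survive. In the forward sense palladium must take up 13 before it meets 12, and ynone 14 must close in the six-membered sense through amine adduct 15.

**12 to 11 to 10.** The triple bond is cut back to the aldehyde carbon of 11 (one-carbon homologation), and the O–Si bonds back to 10. Silylation comes first because a free catechol aldehyde is deactivated as its phenoxide. The homologation must avoid alkoxide in a protic solvent, which would strip the aryl silyl ethers.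

**9 to 7 (through 8).** The allylic O–Si bond is cut. The phenol must be free for the key step, while the alcohol is masked so that it neither competes for the aroyl palladium intermediate nor consumes hydrosilane in the reduction. Silylating both hydroxyls and freeing only the phenol is more dependable than a selective monosilylation.

**7 to 6 to 4 and 5.** The alcohol is traced to enal 6, and the side-chain C=C is then cut by a metathesis disconnection into allylphenol 4 and enal 5. The E geometry arises under thermodynamic control in the conjugated enal, and the branched four-carbon end comes from 5 in one operation. A sequence of two directed lithiations on a phenol acetal was weighed for this fragment and set aside. Its second lithiation would have to run beside a methylene group that is both benzylic and allylic and beside an allylic silyl ether, both competing sites for the base. Its side chain would come from an SN2′ opening of a vinyl epoxide with mixed alkene geometry.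

**4 to 3 to 1 and 2.** The C8–CH2 bond is cut by a retro-Claisen step to ether 3, and the O–allyl bond to 1 and 2. In 1 the hydroxyl, iodine and methoxy groups already stand as O1/C8a, C4a and C7 will stand. The only free ortho carbon is the future C8, so the sigmatropic shift has one productive outcome.

## Alternatives that were turned down

**Alternative 1:** The bond cut is C4–C4a. Ring C would be closed last by intramolecular Friedel–Crafts acylation: the (S)-3-aryl-3-aryloxypropanoic acid A1, activated as its mixed anhydride with (CF3CO)2O, attacks C4a and gives flavanone triacetate A2.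
- For it: C4a is the only free position ortho to the ether oxygen and is para to the methoxy group, so the closure has one regiochemical outcome. C2 would be fixed earlier by a stereospecific C–O bond formation, so the enantiomeric purity does not depend on a catalyst acting on a complex flavone. On this point it is stronger than the chosen route.
- Against it: the closure needs strongly acidic, acylating conditions. The C2–O bond of A1 is a benzylic aryl ether that can ionise (racemisation), and the activated acid can lose the phenol by β-elimination. The trisubstituted alkene and the allylic acetate can be protonated, ionised or attacked by the acylium centre. The three acetates of A2 must then be removed with base or acid, and base with a free 4′-phenoxide opens ring C.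
- Comparison: the sequence is linear and of similar length. The chosen strategy joins the pieces under basic, non-ionising conditions that the alkene and the allylic oxygen tolerate, and removes its protecting groups without base.

**Alternative 2:** The bonds cut are C2–C3 and O1–C8a, in a hetero-Diels–Alder sense, with ring A lowered to the dihydro level. The bis(trimethylsilyl) dienol ether A3 and aldehyde 11 would combine under BINOL and Ti(O-i-Pr)4 (tetravalent titanium); acid work-up would give dihydropyranone A4, whose ring A is aromatised afterwards.
- For it: two bonds, ring C and the C2 configuration arise in one catalytic step from the aldehyde itself, without an alkyne and without carbon monoxide. This is more economical in stereochemical terms than a separate reduction.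
- Against it: A3 is a fully substituted cyclic diene whose reacting terminus is a ring carbon flanked by the C8 chain, so its reactivity toward the hindered catalyst–aldehyde complex is uncertain. A3 needs its own multistep preparation from a substituted cyclohexane-1,3-dione with regiochemical control of O-methylation. Above all, A4 must lose two hydrogens at C5–C6 after C2 is set, and oxidants that aromatise ring A can equally dehydrogenate C2–C3 to the flavone or attack the allylic positions of the chain.
- Comparison: the chosen strategy keeps ring A aromatic from the first step and places no oxidation after the stereocentre.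

**Alternative 3:** The bond cut is C3=C4. Triene A5 has a vinyl group on C2 and a 1-(tert-butyldimethylsilyloxy)vinyl group on C4a. Ring-closing metathesis with second-generation Grubbs catalyst, RuCl2(=CHPh)(H2IMes)(PCy3), would expel ethylene and give the 4-silyloxy-2H-chromene A6, which is hydrolysed to the flavanone.
- For it: closure is neutral. A6 is the tert-butyldimethylsilyl counterpart of 17, so it unmasks to the ketone without touching C2. C2 would be set beforehand by an enantioselective allylic etherification of predictable sense, and no pressure equipment is needed. On these points it is as strong as or stronger than the chosen route.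
- Against it: A5 holds three olefins. The electron-rich 1,1-disubstituted enol ether engages the carbene slowly. The vinyl group can instead close onto the C8 side-chain alkene to a seven-membered ring, destroying the chain. The C2–O bond of A5 is both allylic and benzylic, so ruthenium hydride isomerisation or ionisation can erase the stereocentre. The etherification would have to be run on a phenol flanked by an acyl group and the chain, and ring A would need an extra acetyl group.
- Comparison: the chosen strategy has only one, unreactive olefin present during ring closure and draws ring C from three simple components.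

Key step: step 8

Remarks on the chemistry (assumptions):
- 2-Iodo-5-methoxyphenol 1 is taken to be a purchasable compound.
- Which antipode of the bisphosphine gives 2S in step 9 is to be fixed by a trial run on 16; the (S) ligand is written as the working choice.
- TBS stands for tert-butyldimethylsilyl.

## Route

Step 1
Reactants: 1 2-iodo-5-methoxyphenol; 2 allyl bromide
Product: 3 2-(allyloxy)-1-iodo-4-methoxybenzene
Conditions: K2CO3, acetone, reflux
Reagents that add atoms: none
Why: Williamson ether synthesis on an acidic phenol with a reactive allylic halide; the carbonate medium in acetone favours O-alkylation.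

Step 2
Reactants: 3 2-(allyloxy)-1-iodo-4-methoxybenzene
Product: 4 2-allyl-6-iodo-3-methoxyphenol
Conditions: PhNEt2, 190 °C, argon, dark
Reagents that add atoms: none
Why: Aromatic Claisen rearrangement; the [3,3] shift can end productively only at the free ortho carbon between the two oxygens, because the other ortho carbon bears iodine and cannot re-aromatise by tautomerisation. The amine solvent keeps the product phenol from adding to its own alkene.

Step 3
Reactants: 4 2-allyl-6-iodo-3-methoxyphenol; 5 methacrolein (2-methylprop-2-enal)
Product: 6 (E)-4-(2-hydroxy-3-iodo-6-methoxyphenyl)-2-methylbut-2-enal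
Conditions: 5 (5 equiv), second-generation Hoveyda–Grubbs catalyst RuCl2(=CH-C6H4-2-O-i-Pr)(H2IMes) (5 mol %), 1,4-benzoquinone (10 mol %), CH2Cl2, 40 °C
Reagents that add atoms: none
Why: Olefin cross-metathesis of a terminal olefin with an electron-poor 1,1-disubstituted partner that dimerises slowly; the conjugated α-methyl enal forms under thermodynamic control as the E isomer, which fixes the side-chain geometry of the target. Aryl iodide and free phenol are tolerated by the ruthenium carbene, and the quinone suppresses double-bond migration.

Step 4
Reactants: 6 (E)-4-(2-hydroxy-3-iodo-6-methoxyphenyl)-2-methylbut-2-enal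
Product: 7 2-[(E)-4-hydroxy-3-methylbut-2-enyl]-6-iodo-3-methoxyphenol
Conditions: NaBH4, CeCl3·7H2O, MeOH, 0 °C
Reagents that add atoms: none
Why: Luche reduction; 1,2-selective hydride addition to the enal is fast and precedes any conjugate addition of the phenol. Alkene geometry and aryl iodide are untouched.

Step 5
Reactants: 7 2-[(E)-4-hydroxy-3-methylbut-2-enyl]-6-iodo-3-methoxyphenol
Product: 9 2-[(E)-4-(tert-butyldimethylsilyloxy)-3-methylbut-2-enyl]-6-iodo-3-methoxyphenol, via bis-silyl ether 8 (not isolated)
Conditions: TBSCl (2.5 equiv), imidazole, DMF, rt; then K2CO3 (cat.), MeOH, rt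
Reagents that add atoms: tert-butyldimethylsilyl chloride (TBSCl), CC(C)(C)[Si](C)(C)Cl
Why: Silylation of both hydroxyls, then base-catalysed methanolysis of the aryl silyl ether only; the iodophenoxide is a far better leaving group from silicon than the primary alkoxide, so the allylic silyl ether stays.

Step 6
Reactants: 10 3,4-dihydroxybenzaldehyde
Product: 11 3,4-bis(tert-butyldimethylsilyloxy)benzaldehyde
Conditions: TBSCl (2.4 equiv), imidazole, DMF, rt
Reagents that add atoms: tert-butyldimethylsilyl chloride (TBSCl), CC(C)(C)[Si](C)(C)Cl
Why: Standard silylation of a catechol; silyl ethers are chosen because they can later be removed with buffered HF, without base and without hydrogen.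

Step 7
Reactants: 11 3,4-bis(tert-butyldimethylsilyloxy)benzaldehyde
Product: 12 4-ethynyl-1,2-bis(tert-butyldimethylsilyloxy)benzene
Conditions: Me3SiCHN2, LiN(i-Pr)2, THF, −78 °C; then 11, −78 to 0 °C; H2O
Reagents that add atoms: trimethylsilyldiazomethane, C[Si](C)(C)C=[N+]=[N-]
Why: Colvin rearrangement; the lithiated diazomethane adds to the aldehyde, Peterson elimination and loss of N2 give an alkylidene carbene, and a 1,2-hydrogen shift gives the terminal alkyne. No alkoxide in a protic solvent is present, so the aryl silyl ethers, which K2CO3 in MeOH would cleave, are kept.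

Step 8
Reactants: 9 2-[(E)-4-(tert-butyldimethylsilyloxy)-3-methylbut-2-enyl]-6-iodo-3-methoxyphenol; 12 4-ethynyl-1,2-bis(tert-butyldimethylsilyloxy)benzene; 13 carbon monoxide
Product: 16 2-[3,4-bis(tert-butyldimethylsilyloxy)phenyl]-8-[(E)-4-(tert-butyldimethylsilyloxy)-3-methylbut-2-enyl]-7-methoxy-4H-chromen-4-one, via hydroxyaryl ynone 14 (not isolated), via diethylamino enone 15 (not isolated)
Conditions: PdCl2(PPh3)2 (5 mol %), CO (20 bar), Et2NH, 100 °C, autoclave, no copper salt
Reagents that add atoms: none
Why: Zerovalent palladium, formed from PdCl2(PPh3)2 under CO and amine, inserts into the C–I bond of 9; the electron-rich aryl palladium iodide takes up 13, and the aroyl palladium species couples with the acetylide that Et2NH forms from 12, releasing ynone 14 and forming C4a–C4 and C4–C3. The closest known reaction type is the palladium-catalysed carbonylative Sonogashira coupling and annulation of 2-iodophenols with terminal aryl acetylenes to flavones. Et2NH then adds to 14 to give the vinylogous amide 15, and the neighbouring phenol displaces the amine at the same carbon by addition–elimination, which forms O1–C2. This closure of ring C is 6-endo-trig on 15 and corresponds to the 6-endo-dig oxa-Michael outcome on 14. No stereocentre is created, because C2 is trigonal in 16. Carbonylative coupling must win over direct coupling, which CO pressure, the absence of a copper co-catalyst and the electron-rich iodide secure; alkyne capture must also win over capture of the aroyl palladium species by the amine, as is usual for this reaction type in neat Et2NH. Closure must be 6-endo and not 5-exo, and this is secured because in 15 only the carbon that bears ring B is electrophilic. The silyl ethers and the isolated trisubstituted alkene are not substrates for the catalyst, and the iodine is meta to the chain, so no intramolecular Heck path exists.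

Step 9
Reactants: 16 2-[3,4-bis(tert-butyldimethylsilyloxy)phenyl]-8-[(E)-4-(tert-butyldimethylsilyloxy)-3-methylbut-2-enyl]-7-methoxy-4H-chromen-4-one
Product: 18 (2S)-2-[3,4-bis(tert-butyldimethylsilyloxy)phenyl]-8-[(E)-4-(tert-butyldimethylsilyloxy)-3-methylbut-2-enyl]-7-methoxychroman-4-one, via silyl enol ether 17 (not isolated)
Conditions: Cu(OAc)2 (5 mol %), (S)-DTBM-SEGPHOS (5.5 mol %), (EtO)2MeSiH (3 equiv), toluene, 0 °C to rt, no alcohol additive; then sat. aq. NH4Cl
Reagents that add atoms: none
Why: Copper hydride catalysed asymmetric conjugate reduction, a reaction type known for β,β-disubstituted cyclic enones and 2-substituted chromones. The silane reduces Cu(OAc)2 to a monovalent copper hydride bound to the bisphosphine, which delivers hydride to C2 on the face chosen by the ligand and so sets 2S. The copper enolate is silylated at once to 17, which blocks ring opening and 1,2-reduction; mild hydrolysis then gives the ketone, and protonation at C3 creates no stereocentre.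

Step 10
Reactants: 18 (2S)-2-[3,4-bis(tert-butyldimethylsilyloxy)phenyl]-8-[(E)-4-(tert-butyldimethylsilyloxy)-3-methylbut-2-enyl]-7-methoxychroman-4-one
Product: 19 (2S)-2-(3,4-dihydroxyphenyl)-8-[(E)-4-hydroxy-3-methylbut-2-enyl]-7-methoxychroman-4-one (CNP0503781.1)
Conditions: HF·pyridine, pyridine, THF, 0 °C to rt; work-up kept at or below pH 7
Reagents that add atoms: none
Why: Fluoride desilylation under acidic buffering cleaves the three Si–O bonds while no phenoxide is present, so C2 cannot epimerise by ring opening. Alkene, allylic alcohol, methyl ether and catechol are stable to these conditions.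

## Compound list

1 | 2-iodo-5-methoxyphenol | COc1ccc(I)c(O)c1 | starting material
2 | allyl bromide (3-bromoprop-1-ene) | C=CCBr | starting material
3 | 2-(allyloxy)-1-iodo-4-methoxybenzene | COc1ccc(I)c(OCC=C)c1 | intermediate
4 | 2-allyl-6-iodo-3-methoxyphenol | COc1ccc(I)c(O)c1CC=C | intermediate
5 | methacrolein (2-methylprop-2-enal) | CC(=C)C=O | starting material
6 | (E)-4-(2-hydroxy-3-iodo-6-methoxyphenyl)-2-methylbut-2-enal | COc1ccc(I)c(O)c1C/C=C(\C)C=O | intermediate
7 | 2-[(E)-4-hydroxy-3-methylbut-2-enyl]-6-iodo-3-methoxyphenol | COc1ccc(I)c(O)c1C/C=C(\C)CO | intermediate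
8 | bis-TBS ether of 7, silylated on the phenol and the allylic oxygen (formed and consumed in the flask) | COc1ccc(I)c(O[Si](C)(C)C(C)(C)C)c1C/C=C(\C)CO[Si](C)(C)C(C)(C)C | intermediate
9 | 2-[(E)-4-(tert-butyldimethylsilyloxy)-3-methylbut-2-enyl]-6-iodo-3-methoxyphenol | COc1ccc(I)c(O)c1C/C=C(\C)CO[Si](C)(C)C(C)(C)C | intermediate
10 | 3,4-dihydroxybenzaldehyde | O=Cc1ccc(O)c(O)c1 | starting material
11 | 3,4-bis(tert-butyldimethylsilyloxy)benzaldehyde | O=Cc1ccc(O[Si](C)(C)C(C)(C)C)c(O[Si](C)(C)C(C)(C)C)c1 | intermediate
12 | 4-ethynyl-1,2-bis(tert-butyldimethylsilyloxy)benzene | C#Cc1ccc(O[Si](C)(C)C(C)(C)C)c(O[Si](C)(C)C(C)(C)C)c1 | intermediate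
13 | carbon monoxide | [C-]#[O+] | starting material
14 | 3-[3,4-bis(TBS-oxy)phenyl]-1-{3-[(E)-4-(TBS-oxy)-3-methylbut-2-enyl]-2-hydroxy-4-methoxyphenyl}prop-2-yn-1-one (formed and consumed in the flask) | COc1ccc(C(=O)C#Cc2ccc(O[Si](C)(C)C(C)(C)C)c(O[Si](C)(C)C(C)(C)C)c2)c(O)c1C/C=C(\C)CO[Si](C)(C)C(C)(C)C | intermediate
15 | 3-[3,4-bis(TBS-oxy)phenyl]-3-(diethylamino)-1-{3-[(E)-4-(TBS-oxy)-3-methylbut-2-enyl]-2-hydroxy-4-methoxyphenyl}prop-2-en-1-one, geometry of the enaminone double bond not defined (formed and consumed in the flask) | COc1ccc(C(=O)C=C(N(CC)CC)c2ccc(O[Si](C)(C)C(C)(C)C)c(O[Si](C)(C)C(C)(C)C)c2)c(O)c1C/C=C(\C)CO[Si](C)(C)C(C)(C)C | intermediate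
16 | 2-[3,4-bis(TBS-oxy)phenyl]-8-[(E)-4-(TBS-oxy)-3-methylbut-2-enyl]-7-methoxy-4H-chromen-4-one | COc1ccc2c(c1C/C=C(\C)CO[Si](C)(C)C(C)(C)C)OC(c1ccc(O[Si](C)(C)C(C)(C)C)c(O[Si](C)(C)C(C)(C)C)c1)=CC2=O | intermediate
17 | (2S)-2-[3,4-bis(TBS-oxy)phenyl]-8-[(E)-4-(TBS-oxy)-3-methylbut-2-enyl]-4-[diethoxy(methyl)silyloxy]-7-methoxy-2H-chromene (formed and consumed in the flask) | COc1ccc2c(c1C/C=C(\C)CO[Si](C)(C)C(C)(C)C)O[C@H](c1ccc(O[Si](C)(C)C(C)(C)C)c(O[Si](C)(C)C(C)(C)C)c1)C=C2O[Si](C)(OCC)OCC | intermediate
18 | (2S)-2-[3,4-bis(TBS-oxy)phenyl]-8-[(E)-4-(TBS-oxy)-3-methylbut-2-enyl]-7-methoxychroman-4-one | COc1ccc2c(c1C/C=C(\C)CO[Si](C)(C)C(C)(C)C)O[C@H](c1ccc(O[Si](C)(C)C(C)(C)C)c(O[Si](C)(C)C(C)(C)C)c1)CC2=O | intermediate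
19 | (2S)-2-(3,4-dihydroxyphenyl)-8-[(E)-4-hydroxy-3-methylbut-2-enyl]-7-methoxychroman-4-one | COc1ccc2c(c1C/C=C(\C)CO)O[C@H](c1ccc(O)c(O)c1)CC2=O | target

## Step count and least certain steps

Total step count: 10 steps. Longest linear sequence: 8 steps (steps 1, 2, 3, 4, 5, 8, 9 and 10 from 1); the alkyne branch is 2 steps (6 and 7).

**Step 8 (key step).**
- Risk: coupling of the aryl palladium species with the alkyne before carbon monoxide is taken up, followed by closure to a five-membered oxygen ring. Capture of the aroyl palladium species by the amine solvent and loss of aryl silyl groups in hot amine are further risks.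
- Fallback (no palladium, no carbon monoxide): 12 is deprotonated with n-BuLi and acylated with N-methoxy-N-methylcarbamoyl chloride to give 3-[3,4-bis(tert-butyldimethylsilyloxy)phenyl]-N-methoxy-N-methylprop-2-ynamide F1. The phenol of 9 is deprotonated with MeMgCl, the iodide is exchanged with i-PrMgCl·LiCl, and the aryl magnesium species is added to F1. This gives ynone 14, where the route is rejoined; Et2NH in EtOH then closes 14 through 15 to 16.

**Step 9.**
- Risk: slow hydride transfer to an electron-rich vinylogous ester, competing 1,2-reduction, ring opening of the enolate before silylation, and insufficient facial selectivity. A wrong facial sense alone is answered by the antipodal ligand.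
- Fallback (kinetic resolution instead of enantioselective catalysis): 16 is reduced without stereocontrol by conjugate hydride addition with LiBH(s-Bu)3 in THF at −78 °C to the racemic flavanone F2. F2 is resolved by asymmetric transfer hydrogenation with RuCl(p-cymene)[(R,R)-TsDPEN] and HCO2H/Et3N. By analogy with aryl ketones, this catalyst should reduce the 2R enantiomer to the cis (2R,4R)-flavan-4-ol F3 and leave 18, which is separated and carried into step 10. At most half of the material is recovered.

**Step 3.**
- Risk: migration of the allyl double bond into conjugation with the ring, slow turnover with the 1,1-disubstituted partner, and conjugate addition of the phenol to the new enal.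
- Fallback (Wittig olefination instead of metathesis): 4 is ozonised (O3, CH2Cl2/MeOH, −78 °C; Me2S); the arylacetaldehyde closes onto the phenol to give the lactol 7-iodo-4-methoxy-2,3-dihydro-1-benzofuran-2-ol F4. Wittig reaction of F4 with Ph3P=C(CH3)CO2Et in toluene at 80 °C opens the lactol to ethyl (E)-4-(2-hydroxy-3-iodo-6-methoxyphenyl)-2-methylbut-2-enoate F5. Reduction of F5 with i-Bu2AlH in CH2Cl2 at −78 °C gives 7, where the route is rejoined.

**Step 2.**
- Risk: slow rearrangement into the crowded position between two oxygens, migration toward the iodine-bearing carbon with loss of iodine or onward para migration, and addition of the product phenol to its alkene at high temperature.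
- Fallback (direct C-allylation instead of a sigmatropic shift): the sodium phenoxide of 1 (NaH, toluene) is alkylated with 2 in the non-polar medium, where alkylation at the free ortho carbon competes well with O-alkylation. This gives 4 directly, and any 3 formed is recycled.

## Further compounds

F1 | step 8 | 3-[3,4-bis(tert-butyldimethylsilyloxy)phenyl]-N-methoxy-N-methylprop-2-ynamide | CON(C)C(=O)C#Cc1ccc(O[Si](C)(C)C(C)(C)C)c(O[Si](C)(C)C(C)(C)C)c1
F2 | step 9 | racemic 2-[3,4-bis(TBS-oxy)phenyl]-8-[(E)-4-(TBS-oxy)-3-methylbut-2-enyl]-7-methoxychroman-4-one | COc1ccc2c(c1C/C=C(\C)CO[Si](C)(C)C(C)(C)C)OC(c1ccc(O[Si](C)(C)C(C)(C)C)c(O[Si](C)(C)C(C)(C)C)c1)CC2=O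
F3 | step 9 | (2R,4R)-2-[3,4-bis(TBS-oxy)phenyl]-8-[(E)-4-(TBS-oxy)-3-methylbut-2-enyl]-7-methoxychroman-4-ol | COc1ccc2c(c1C/C=C(\C)CO[Si](C)(C)C(C)(C)C)O[C@@H](c1ccc(O[Si](C)(C)C(C)(C)C)c(O[Si](C)(C)C(C)(C)C)c1)C[C@H]2O
F4 | step 3 | 7-iodo-4-methoxy-2,3-dihydro-1-benzofuran-2-ol | COc1ccc(I)c2OC(O)Cc12
F5 | step 3 | ethyl (E)-4-(2-hydroxy-3-iodo-6-methoxyphenyl)-2-methylbut-2-enoate | COc1ccc(I)c(O)c1C/C=C(\C)C(=O)OCC
F0 | step 2 | none | none
A1 | alternative 1 | (S)-3-(3,4-diacetoxyphenyl)-3-{2-[(E)-4-acetoxy-3-methylbut-2-enyl]-3-methoxyphenoxy}propanoic acid | COc1cccc(O[C@H](c2ccc(OC(C)=O)c(OC(C)=O)c2)CC(=O)O)c1C/C=C(\C)COC(C)=O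
A2 | alternative 1 | (S)-flavanone triacetate | COc1ccc2c(c1C/C=C(\C)COC(C)=O)O[C@H](c1ccc(OC(C)=O)c(OC(C)=O)c1)CC2=O
A3 | alternative 2 | bis(trimethylsilyl) dienol ether with ring A at the cyclohexadiene level | COC1=C(C/C=C(\C)CO[Si](C)(C)C(C)(C)C)C(O[Si](C)(C)C)=C(C(=C)O[Si](C)(C)C)CC1
A4 | alternative 2 | (S)-5,6-dihydroflavanone, fully silylated | COC1=C(C/C=C(\C)CO[Si](C)(C)C(C)(C)C)C2=C(CC1)C(=O)C[C@@H](c1ccc(O[Si](C)(C)C(C)(C)C)c(O[Si](C)(C)C(C)(C)C)c1)O2
A5 | alternative 3 | (S)-aryl 1-arylallyl ether with a 1-(tert-butyldimethylsilyloxy)vinyl group on C4a | COc1ccc(C(=C)O[Si](C)(C)C(C)(C)C)c(O[C@H](c2ccc(O[Si](C)(C)C(C)(C)C)c(O[Si](C)(C)C(C)(C)C)c2)C=C)c1C/C=C(\C)CO[Si](C)(C)C(C)(C)C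
A6 | alternative 3 | (S)-2-aryl-4-(tert-butyldimethylsilyloxy)-2H-chromene | COc1ccc2c(c1C/C=C(\C)CO[Si](C)(C)C(C)(C)C)O[C@H](c1ccc(O[Si](C)(C)C(C)(C)C)c(O[Si](C)(C)C(C)(C)C)c1)C=C2O[Si](C)(C)C(C)(C)C
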